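**Retrosynthetic overview**

1. Target 21 is numbered as a 3a,4,5,7a-tetrahydro-1H-indene (C-1 CHMe, C-2=C-3(Me), C-3a/C-7a trans ring fusion, C-4 and C-5 quaternary, C-6=C-7(Me)); it comes from methyl ester 20 by thiolate demethylation.
2. Five-membered ring: its C-2=C-3 alkene lies between two sp3 CH carbons (C-1, C-3a), so C-2 and C-3 can be the two α-carbons of a sulfone; 20 arises from thiane 1,1-dioxide 17 (one ring atom more) by Ramberg–Bäcklund extrusion of SO2.
3. 17 arises from open-chain sulfone 16 by intramolecular Diels–Alder reaction (C-3a–C-7a and C-4–C-5 bonds), a copy of the presumed biosynthesis in which SO2 replaces the (Z)-alkene of the tether. Ring order: cyclohexene and thiane together, then contraction to the cyclopentene, all in one flask.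
4. 16 comes from sulfide 14, built from aldehyde 10 by three Wittig homologations with Ph3P=C(Me)CHO and one Horner–Wadsworth–Emmons reaction.
5. 10 comes from thioacetate 6 (from methyl (R)-lactate 1, Mitsunobu inversion) and (2S)-3-bromo-2-methylpropan-1-ol 7; these two centres (one kept as C-1, one sacrificial next to sulfur) steer the cycloaddition.

Key step: step 13

**Route**

Step 1
Reactants: 1 methyl (R)-lactate
Product: 2 methyl (2R)-2-(tert-butyldimethylsilyloxy)propanoate
Conditions: TBSCl, imidazole, DMF, 0 °C to rt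
Reagents that add atoms: tert-butyldimethylsilyl chloride, CC(C)(C)[Si](C)(C)Cl
Why: O-Silylation of the secondary alcohol protects it for the hydride reduction and does not touch the stereocentre.

Step 2
Reactants: 2 methyl (2R)-2-(tert-butyldimethylsilyloxy)propanoate
Product: 3 (2R)-2-(tert-butyldimethylsilyloxy)propanal
Conditions: i-Bu2AlH (1.05 equiv), CH2Cl2, −78 °C; aq. potassium sodium tartrate work-up
Reagents that add atoms: none
Why: Partial ester reduction with i-Bu2AlH should stop at the aluminium hemiacetal at low temperature, and the α-silyloxy centre is not enolised.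

Step 3
Reactants: 3 (2R)-2-(tert-butyldimethylsilyloxy)propanal
Product: 4 methyl (2E,4R)-4-(tert-butyldimethylsilyloxy)-2-methylpent-2-enoate
Conditions: Ph3P=C(Me)CO2Me, CH2Cl2, rt
Reagents that add atoms: methyl 2-(triphenylphosphoranylidene)propanoate, COC(=O)C(C)=P(c1ccccc1)(c1ccccc1)c1ccccc1
Why: Wittig olefination with a stabilised ylide should give the (E)-trisubstituted enoate (ester trans to the chain) without racemising the aldehyde.

Step 4
Reactants: 4 methyl (2E,4R)-4-(tert-butyldimethylsilyloxy)-2-methylpent-2-enoate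
Product: 5 methyl (2E,4R)-4-hydroxy-2-methylpent-2-enoate
Conditions: HF·pyridine, pyridine, THF, 0 °C to rt
Reagents that add atoms: none
Why: Fluoride-mediated desilylation frees the allylic alcohol, which cannot lactonise because of the (E)-geometry, and the carbinol centre is untouched.

Step 5
Reactants: 5 methyl (2E,4R)-4-hydroxy-2-methylpent-2-enoate
Product: 6 methyl (2E,4S)-4-(acetylsulfanyl)-2-methylpent-2-enoate
Conditions: PPh3, DIAD, AcSH, THF, 0 °C to rt
Reagents that add atoms: thioacetic acid, CC(=O)S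
Why: Mitsunobu reaction, in which thioacetate displaces the oxyphosphonium group by SN2 with inversion (R to S), the fully substituted conjugated α-carbon disfavouring the SN2′ path.

Step 6
Reactants: 6 methyl (2E,4S)-4-(acetylsulfanyl)-2-methylpent-2-enoate; 7 (2S)-3-bromo-2-methylpropan-1-ol
Product: 9 methyl (2E,4S)-4-{[(2S)-3-hydroxy-2-methylpropyl]sulfanyl}-2-methylpent-2-enoate, via allylic thiol 8 (not isolated)
Conditions: K2CO3, MeOH (degassed), 0 °C to rt
Reagents that add atoms: none
Why: Methanolysis of the thioester frees the thiolate, which is captured at once by SN2 alkylation at the primary bromide (thioether synthesis), so neither stereocentre is involved.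

Step 7
Reactants: 9 methyl (2E,4S)-4-{[(2S)-3-hydroxy-2-methylpropyl]sulfanyl}-2-methylpent-2-enoate
Product: 10 methyl (2E,4S)-2-methyl-4-{[(2S)-2-methyl-3-oxopropyl]sulfanyl}pent-2-enoate
Conditions: Dess–Martin periodinane, CH2Cl2, 0 °C to rt
Reagents that add atoms: none
Why: Dess–Martin oxidation of the primary alcohol under near-neutral conditions should spare the sulfide and keep the α-methyl aldehyde from epimerising.

Step 8
Reactants: 10 methyl (2E,4S)-2-methyl-4-{[(2S)-2-methyl-3-oxopropyl]sulfanyl}pent-2-enoate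
Product: 11 methyl (2E,4S)-4-{[(2S,3E)-2,4-dimethyl-5-oxopent-3-en-1-yl]sulfanyl}-2-methylpent-2-enoate
Conditions: Ph3P=C(Me)CHO, PhMe, 60 °C
Reagents that add atoms: 2-(triphenylphosphoranylidene)propanal, CC(C=O)=P(c1ccccc1)(c1ccccc1)c1ccccc1
Why: Wittig olefination with the formyl-stabilised ylide should give the (E)-enal (chain and formyl group trans) under non-basic conditions that leave the α-centre intact.

Step 9
Reactants: 11 methyl (2E,4S)-4-{[(2S,3E)-2,4-dimethyl-5-oxopent-3-en-1-yl]sulfanyl}-2-methylpent-2-enoate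
Product: 12 methyl (2E,4S)-2-methyl-4-{[(2S,3E,5E)-2,4,6-trimethyl-7-oxohepta-3,5-dien-1-yl]sulfanyl}pent-2-enoate
Conditions: Ph3P=C(Me)CHO, PhMe, 100 °C
Reagents that add atoms: 2-(triphenylphosphoranylidene)propanal, CC(C=O)=P(c1ccccc1)(c1ccccc1)c1ccccc1
Why: A second Wittig homologation with the same stabilised ylide should add the next (E)-C(Me)=CH unit.

Step 10
Reactants: 12 methyl (2E,4S)-2-methyl-4-{[(2S,3E,5E)-2,4,6-trimethyl-7-oxohepta-3,5-dien-1-yl]sulfanyl}pent-2-enoate
Product: 13 methyl (2E,4S)-2-methyl-4-{[(2S,3E,5E,7E)-2,4,6,8-tetramethyl-9-oxonona-3,5,7-trien-1-yl]sulfanyl}pent-2-enoate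
Conditions: Ph3P=C(Me)CHO, PhMe, 100 °C
Reagents that add atoms: 2-(triphenylphosphoranylidene)propanal, CC(C=O)=P(c1ccccc1)(c1ccccc1)c1ccccc1
Why: A third Wittig homologation should give the (E,E,E)-trienal that carries all methyl branches of the chain.

Step 11
Reactants: 13 methyl (2E,4S)-2-methyl-4-{[(2S,3E,5E,7E)-2,4,6,8-tetramethyl-9-oxonona-3,5,7-trien-1-yl]sulfanyl}pent-2-enoate
Product: 14 methyl (2E,4S)-2-methyl-4-{[(2S,3E,5E,7E,9E)-2,4,6,8-tetramethyl-10-phenyldeca-3,5,7,9-tetraen-1-yl]sulfanyl}pent-2-enoate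
Conditions: (EtO)2P(O)CH2Ph, NaN(SiMe3)2, THF, −78 °C; then 13, −78 to 0 °C
Reagents that add atoms: diethyl benzylphosphonate, CCOP(=O)(Cc1ccccc1)OCC
Why: Horner–Wadsworth–Emmons olefination with the preformed benzylphosphonate anion should give the (E)-styryl terminus, cold addition letting carbonyl addition outrun proton transfer from the carbon next to sulfur.

Step 12
Reactants: 14 methyl (2E,4S)-2-methyl-4-{[(2S,3E,5E,7E,9E)-2,4,6,8-tetramethyl-10-phenyldeca-3,5,7,9-tetraen-1-yl]sulfanyl}pent-2-enoate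
Product: 16 methyl (2E,4S)-2-methyl-4-{[(2S,3E,5E,7E,9E)-2,4,6,8-tetramethyl-10-phenyldeca-3,5,7,9-tetraen-1-yl]sulfonyl}pent-2-enoate, via sulfoxide 15 (not isolated)
Conditions: (NH4)6Mo7O24·4H2O (10 mol%), 30% H2O2, EtOH/THF, 0 °C to rt
Reagents that add atoms: hydrogen peroxide, OO
Why: Molybdate-catalysed peroxide oxidation (chemoselective S-oxidation) should take the sulfide through the sulfoxide to the sulfone faster than it attacks the C=C bonds, and no carbon stereocentre changes.

Step 13
Reactants: 16 methyl (2E,4S)-2-methyl-4-{[(2S,3E,5E,7E,9E)-2,4,6,8-tetramethyl-10-phenyldeca-3,5,7,9-tetraen-1-yl]sulfonyl}pent-2-enoate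
Product: 20 methyl (1R,3aR,4R,5S,7aS)-1,3,4,5,7-pentamethyl-5-[(1E,3E)-2-methyl-4-phenylbuta-1,3-dien-1-yl]-3a,4,5,7a-tetrahydro-1H-indene-4-carboxylate, via thiane dioxide cycloadduct 17 (not isolated), via bromo sulfone 18 (not isolated), via episulfone 19 (not isolated)
Conditions: PhMe (5 mM), BHT, 140 °C, sealed tube; then 0 °C, t-BuOH/CH2Cl2, KOH/Al2O3, CBr2F2, 0 °C to rt
Reagents that add atoms: none
Why: Heating should close sulfone 16 by an intramolecular Diels–Alder reaction (diene = the first two C=C bonds of the tetraene, dienophile = the (E)-enoate, joined by a four-atom tether through sulfur) to thiane 1,1-dioxide 17, and in the same flask KOH/Al2O3 with CBr2F2 brominates a sulfone α-carbon (18), the other α-carbanion displaces bromide to give episulfone 19, and cheletropic loss of SO2 leaves the C-2=C-3 alkene (Ramberg–Bäcklund reaction). The closest known reaction types are the cycloaddition of ester-terminated deca-1,7,9-trienes to trans-fused bicycles and the Ramberg–Bäcklund contraction of thiane 1,1-dioxides to cyclopentenes. The cyclohexene closes by [4+2] cycloaddition (C-3a–C-7a and C-4–C-5 bonds), the thiane closes as the six-membered tether ring of the same cycloaddition, and the five-membered ring arises from the thiane by 3-exo-tet closure to the episulfone and extrusion of SO2. C-5 and C-7a are fixed by the (E,E)-diene and C-4 and C-3a by the (E)-enoate (suprafacial addition on both partners), the trans ring fusion by the endo-ester transition state in which the α-methyl group of the enoate points away from the diene, and the absolute sense by the chair-like tether in which the methyl groups on both tether stereocentres are equatorial and allylic 1,3-strain at the enoate is minimal. The step needs endo and π-facial selectivity in the cycloaddition, which the two pre-set stereocentres should secure, and a single alkene position in the contraction, which is secured because only the two carbons next to sulfur can form the double bond; the sulfone-bearing control stereocentre becomes sp2, while C-1, C-3a and C-7a carry no acidic hydrogen and should keep their configuration.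

Step 14
Reactants: 20 methyl (1R,3aR,4R,5S,7aS)-1,3,4,5,7-pentamethyl-5-[(1E,3E)-2-methyl-4-phenylbuta-1,3-dien-1-yl]-3a,4,5,7a-tetrahydro-1H-indene-4-carboxylate
Product: 21 27-nor-zyggomphic acid B, (1R,3aR,4R,5S,7aS)-1,3,4,5,7-pentamethyl-5-[(1E,3E)-2-methyl-4-phenylbuta-1,3-dien-1-yl]-3a,4,5,7a-tetrahydro-1H-indene-4-carboxylic acid
Conditions: NaSEt, DMF, 90 °C; then 1 M HCl
Reagents that add atoms: none
Why: SN2 demethylation by thiolate (alkyl–oxygen cleavage) should free the acid although the acyl carbon sits between two quaternary centres, and no stereocentre is involved.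

**Compound list**

1 | methyl (R)-lactate | C[C@@H](O)C(=O)OC | starting material
2 | methyl (2R)-2-(tert-butyldimethylsilyloxy)propanoate | C[C@@H](O[Si](C)(C)C(C)(C)C)C(=O)OC | intermediate
3 | (2R)-2-(tert-butyldimethylsilyloxy)propanal | C[C@@H](O[Si](C)(C)C(C)(C)C)C=O | intermediate
4 | methyl (2E,4R)-4-(tert-butyldimethylsilyloxy)-2-methylpent-2-enoate | COC(=O)/C(C)=C/[C@@H](C)O[Si](C)(C)C(C)(C)C | intermediate
5 | methyl (2E,4R)-4-hydroxy-2-methylpent-2-enoate | COC(=O)/C(C)=C/[C@@H](C)O | intermediate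
6 | methyl (2E,4S)-4-(acetylsulfanyl)-2-methylpent-2-enoate | COC(=O)/C(C)=C/[C@H](C)SC(C)=O | intermediate
7 | (2S)-3-bromo-2-methylpropan-1-ol | BrC[C@@H](C)CO | starting material
8 | methyl (2E,4S)-2-methyl-4-sulfanylpent-2-enoate (allylic thiol, present as thiolate) | COC(=O)/C(C)=C/[C@H](C)S | intermediate
9 | methyl (2E,4S)-4-{[(2S)-3-hydroxy-2-methylpropyl]sulfanyl}-2-methylpent-2-enoate | COC(=O)/C(C)=C/[C@H](C)SC[C@@H](C)CO | intermediate
10 | methyl (2E,4S)-2-methyl-4-{[(2S)-2-methyl-3-oxopropyl]sulfanyl}pent-2-enoate | COC(=O)/C(C)=C/[C@H](C)SC[C@@H](C)C=O | intermediate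
11 | methyl (2E,4S)-4-{[(2S,3E)-2,4-dimethyl-5-oxopent-3-en-1-yl]sulfanyl}-2-methylpent-2-enoate | COC(=O)/C(C)=C/[C@H](C)SC[C@@H](C)/C=C(C)/C=O | intermediate
12 | methyl (2E,4S)-2-methyl-4-{[(2S,3E,5E)-2,4,6-trimethyl-7-oxohepta-3,5-dien-1-yl]sulfanyl}pent-2-enoate | COC(=O)/C(C)=C/[C@H](C)SC[C@@H](C)/C=C(C)/C=C(C)/C=O | intermediate
13 | methyl (2E,4S)-2-methyl-4-{[(2S,3E,5E,7E)-2,4,6,8-tetramethyl-9-oxonona-3,5,7-trien-1-yl]sulfanyl}pent-2-enoate | COC(=O)/C(C)=C/[C@H](C)SC[C@@H](C)/C=C(C)/C=C(C)/C=C(C)/C=O | intermediate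
14 | methyl (2E,4S)-2-methyl-4-{[(2S,3E,5E,7E,9E)-2,4,6,8-tetramethyl-10-phenyldeca-3,5,7,9-tetraen-1-yl]sulfanyl}pent-2-enoate | COC(=O)/C(C)=C/[C@H](C)SC[C@@H](C)/C=C(C)/C=C(C)/C=C(C)/C=C/c1ccccc1 | intermediate
15 | sulfoxide of 14 (sulfinyl in place of sulfanyl; both configurations at sulfur) | COC(=O)/C(C)=C/[C@H](C)S(=O)C[C@@H](C)/C=C(C)/C=C(C)/C=C(C)/C=C/c1ccccc1 | intermediate
16 | methyl (2E,4S)-2-methyl-4-{[(2S,3E,5E,7E,9E)-2,4,6,8-tetramethyl-10-phenyldeca-3,5,7,9-tetraen-1-yl]sulfonyl}pent-2-enoate | COC(=O)/C(C)=C/[C@H](C)S(=O)(=O)C[C@@H](C)/C=C(C)/C=C(C)/C=C(C)/C=C/c1ccccc1 | intermediate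
17 | methyl (1S,4S,4aS,7S,8R,8aS)-1,4,5,7,8-pentamethyl-7-[(1E,3E)-2-methyl-4-phenylbuta-1,3-dien-1-yl]-3,4,4a,7,8,8a-hexahydro-1H-isothiochromene-8-carboxylate 2,2-dioxide (trans-fused; both ring methyl groups next to and β to sulfur equatorial) | CC1=C[C@](C)(/C=C(C)/C=C/c2ccccc2)[C@](C)(C(=O)OC)[C@H]2[C@H](C)S(=O)(=O)C[C@@H](C)[C@H]12 | intermediate
18 | 3-bromo derivative of 17 (bromine on the CH2 carbon next to sulfur; both configurations at that carbon) | CC1=C[C@](C)(/C=C(C)/C=C/c2ccccc2)[C@](C)(C(=O)OC)[C@H]2[C@H](C)S(=O)(=O)C(Br)[C@@H](C)[C@H]12 | intermediate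
19 | episulfone: thiirane 1,1-dioxide fused across C-2 and C-3 of the hexahydroindene skeleton of 20 (either face) | CC1=C[C@](C)(/C=C(C)/C=C/c2ccccc2)[C@](C)(C(=O)OC)[C@H]2C3(C)C(S3(=O)=O)[C@@H](C)[C@H]12 | intermediate
20 | methyl (1R,3aR,4R,5S,7aS)-1,3,4,5,7-pentamethyl-5-[(1E,3E)-2-methyl-4-phenylbuta-1,3-dien-1-yl]-3a,4,5,7a-tetrahydro-1H-indene-4-carboxylate | CC1=C[C@](C)(/C=C(C)/C=C/c2ccccc2)[C@](C)(C(=O)OC)[C@H]2C(C)=C[C@@H](C)[C@H]12 | intermediate
21 | 27-nor-zyggomphic acid B, (1R,3aR,4R,5S,7aS)-1,3,4,5,7-pentamethyl-5-[(1E,3E)-2-methyl-4-phenylbuta-1,3-dien-1-yl]-3a,4,5,7a-tetrahydro-1H-indene-4-carboxylic acid | CC1=C[C@](C)(/C=C(C)/C=C/c2ccccc2)[C@](C)(C(=O)O)[C@H]2C(C)=C[C@@H](C)[C@H]12 | target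

**Step count**

Total step count: 14. Longest linear sequence: 14 steps (1 to 21).

**Steps most likely to fail**

Step 13. The cycloaddition may be too slow, because the diene terminus is fully substituted and two adjacent quaternary centres must form; thermal isomerisation of the polyene or 1,5-hydrogen shifts could then compete, and endo/exo control across the four-atom tether may be poor.

Step 12. Epoxidation of the electron-rich tetraene may compete with the slower sulfoxide-to-sulfone stage. The fallback oxidises sulfur before the polyene exists and sets out from enal 11. Oxidation of 11 with (NH4)6Mo7O24·4H2O and H2O2 should give sulfone enal methyl (2E,4S)-4-{[(2S,3E)-2,4-dimethyl-5-oxopent-3-en-1-yl]sulfonyl}-2-methylpent-2-enoate F1. Two Wittig homologations with Ph3P=C(Me)CHO (PhMe, 100 °C; the ylide is too weakly basic to deprotonate next to the sulfone) should give dienal methyl (2E,4S)-2-methyl-4-{[(2S,3E,5E)-2,4,6-trimethyl-7-oxohepta-3,5-dien-1-yl]sulfonyl}pent-2-enoate F2 and trienal methyl (2E,4S)-2-methyl-4-{[(2S,3E,5E,7E)-2,4,6,8-tetramethyl-9-oxonona-3,5,7-trien-1-yl]sulfonyl}pent-2-enoate F3. Takai iodo-olefination (CrCl2, CHI3, THF, 0 °C) should give vinyl iodide methyl (2E,4S)-4-{[(2S,3E,5E,7E,9E)-10-iodo-2,4,6,8-tetramethyldeca-3,5,7,9-tetraen-1-yl]sulfonyl}-2-methylpent-2-enoate F4. Suzuki–Miyaura coupling of F4 with PhB(OH)2 (Pd(PPh3)4, K3PO4, THF/H2O, 50 °C) comes back to the route at sulfone 16.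

Step 11. Proton transfer from the carbon between sulfur and the enoate to the phosphonate anion may cause double-bond migration or epimerisation and stall the olefination. The fallback replaces the carbanion olefination by a non-basic two-step sequence and sets out from trienal 13. Takai iodo-olefination (CrCl2, CHI3, THF, 0 °C) should give vinyl iodide methyl (2E,4S)-4-{[(2S,3E,5E,7E,9E)-10-iodo-2,4,6,8-tetramethyldeca-3,5,7,9-tetraen-1-yl]sulfanyl}-2-methylpent-2-enoate F5. Suzuki–Miyaura coupling of F5 with PhB(OH)2 (Pd(PPh3)4, K3PO4, THF/H2O, 50 °C) comes back to the route at sulfide 14.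

**Further compounds**

F1 | step 12 | methyl (2E,4S)-4-{[(2S,3E)-2,4-dimethyl-5-oxopent-3-en-1-yl]sulfonyl}-2-methylpent-2-enoate | COC(=O)/C(C)=C/[C@H](C)S(=O)(=O)C[C@@H](C)/C=C(C)/C=O
F2 | step 12 | methyl (2E,4S)-2-methyl-4-{[(2S,3E,5E)-2,4,6-trimethyl-7-oxohepta-3,5-dien-1-yl]sulfonyl}pent-2-enoate | COC(=O)/C(C)=C/[C@H](C)S(=O)(=O)C[C@@H](C)/C=C(C)/C=C(C)/C=O
F3 | step 12 | methyl (2E,4S)-2-methyl-4-{[(2S,3E,5E,7E)-2,4,6,8-tetramethyl-9-oxonona-3,5,7-trien-1-yl]sulfonyl}pent-2-enoate | COC(=O)/C(C)=C/[C@H](C)S(=O)(=O)C[C@@H](C)/C=C(C)/C=C(C)/C=C(C)/C=O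
F4 | step 12 | methyl (2E,4S)-4-{[(2S,3E,5E,7E,9E)-10-iodo-2,4,6,8-tetramethyldeca-3,5,7,9-tetraen-1-yl]sulfonyl}-2-methylpent-2-enoate | COC(=O)/C(C)=C/[C@H](C)S(=O)(=O)C[C@@H](C)/C=C(C)/C=C(C)/C=C(C)/C=C/I
F5 | step 11 | methyl (2E,4S)-4-{[(2S,3E,5E,7E,9E)-10-iodo-2,4,6,8-tetramethyldeca-3,5,7,9-tetraen-1-yl]sulfanyl}-2-methylpent-2-enoate | COC(=O)/C(C)=C/[C@H](C)SC[C@@H](C)/C=C(C)/C=C(C)/C=C(C)/C=C/I
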